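## Structural features

The target is a flavone: a benzo ring A fused to a γ-pyrone ring C, with the aryl ring B attached to C2 of the pyrone through the single bond C2–C1'. Ring A carries a 5-OH, hydrogen-bonded to the C4 carbonyl, and a 7-OMe. Ring B carries four contiguous oxygens (C2'-OMe, C3'-OH, C4'-OMe, C5'-OMe) and one hydrogen, at C6'. There is no stereocenter and no hindered axis, so no stereochemical question arises. The fragile parts are the pyrone ring, which opens when hard nucleophiles add at C2, and the very electron-rich ring B, whose hydroquinone-type precursors oxidize readily in base and air. Ring A and the chromone core are easy, since the 5-OH/7-OMe pattern can be bought. The real difficulty is ring B, where the one free hydroxyl at C3' must be distinguished from two flanking methoxy groups and a third at C5'. The key step uses the fact that C2' to C5' with their oxygens correspond to the four carbons of a 2,3,4-trioxygenated furan plus its ring oxygen, while C1' and C6' are the two carbons of an alkyne on chromone C2.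

## Logic of the disconnections

18 to 17: the O–CH2Ph bond at the C3' oxygen is cut. A benzyl ether is the one protecting group that comes off under neutral conditions without touching four methyl ethers or the pyrone. The forward step must leave the C2=C3 bond unreduced.

17 to 16: the two O–CH3 bonds at the C2' and C5' oxygens are cut. This exposes a 2',5'-hydroquinone, the direct outcome of a furan–alkyne benzannulation. The forward methylation must spare the chelated 5-OH and must not let the hydroquinone oxidize.

16 to 6 and 13: the C1'–C2' and C5'–C6' bonds are cut, which takes ring B apart completely. The gain is large: a tetraoxygenated arene with a differentiated central oxygen becomes a furan in which each oxygen already carries its final or temporary group, plus an alkynyl chromone containing all of rings A and C. The forward step must join furan C5 to the terminal alkyne carbon, must use the alkyne and not the chromone C2=C3 bond, and must open the bridged adduct towards the arene.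

6 to 5 to 4: the O–Si bond and then the O–CH3 bond at C4 are cut. The aromatic furan is thus traced to a butenolide and then to a tetronic acid. Silylation must occur on the lactone oxygen with loss of a C5 proton, and methylation must occur on the C4 oxygen.

4 to 3 to 1 and 2: the C3–C4 bond of the tetronic acid is cut (intramolecular Claisen), then the ester C–O bond. Two commercial two-carbon units, each with its oxygen in place, remain. The enolate of the benzyloxyacetyl carbon, not that of the glycolate carbon, must be the one that cyclizes.

13 to 11: the terminal alkyne carbon (the future C6') is removed, leaving an aldehyde. The one-carbon homologation must run under conditions that the pyrone tolerates.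

11 to 7 and 8: the bond between C3 and the C2 carbon is cut (Claisen), as is the O1–C2 bond (cyclodehydration). Ring A with its oxygen pattern is bought as 7, and 8 brings the formyl carbon at the aldehyde oxidation level as an acetal, so no redox adjustment is needed. The Claisen condensation must work on the polyanion of an unprotected dihydroxyacetophenone.

## Other disconnections considered

Alternative 1: The cut is C2=C3 of ring C. In the forward key step the acyloxy keto ylide A2 would be heated; it is made from a ring A phenacyl phosphorane, O-acylated with the chloride of acid A3. The ylide carbon attacks the aryl ester carbonyl and phosphine oxide is expelled, giving the bis(benzyl) flavone A1. One hydrogenolysis then frees both phenols.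
- In favour: ester olefination by stabilized keto ylides is established for chromones, runs under neutral conditions, and raises no regiochemical question. On mechanistic certainty it is better than the chosen plan.
- Against: it leaves the real problem unsolved. A3, with four contiguous oxygens and a differentiated central one, would need its own multistep synthesis by phenol differentiation and aromatic substitution. The ring A piece requires mono-protection of symmetrical 7, bromination and phosphonium salt formation. The ester carbonyl of A2 is electron-rich and ortho-substituted, so the olefination may be slow.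
- Comparison: the chosen plan creates the ring B pattern from acyclic pieces, whereas this alternative must carry it in ready-made. The end game is equal (one hydrogenolysis). Step economy is expected to favour the chosen plan (9 steps) once the preparation of A3 is counted.

Alternative 2: The cut is C4–C4a. In the forward key step the β-aryloxycinnamic acid A5 would be treated with Eaton's reagent (P2O5 in MeSO3H). The acylium ion attacks an ortho carbon of the 3,5-dimethoxyphenoxy ring to give the pentamethoxy isopropoxy flavone A4. BCl3 would then remove the isopropyl group and the peri 5-O-methyl group.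
- In favour: the nucleophilic ring is symmetrical and doubly activated, so the closure has no regiochemical ambiguity. The reagents are cheap and the sequence from a ring B propiolate is short. On cost and scalability it is better than the chosen plan.
- Against: only the Z isomer of A5 can close ring C. The E isomer could instead acylate the activated C6' of ring B and form an indenone. Hot strong acid may remove the isopropyl group early. After the C3' oxygen is bound to boron, cleavage of the neighbouring methoxy groups becomes a risk. Ring B must again be prefabricated with all four oxygens.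
- Comparison: mechanistically the Friedel–Crafts closure is known and the chosen key step is not. Structurally it does not address the ring B pattern, and its deprotection rests on a finer discrimination than the chosen hydrogenolysis. Step economy would be about equal only if the ring B propiolate were at hand.

Alternative 3: The cut is C4a–C5, so ring A is made. In the forward key step the cinnamoyl triketo ester A7 would be cyclized with KOH in methanol or Mg(OMe)2. C6 attacks the ester carbon and the ring aromatizes to the trihydroxychalcone A6. Oxidative cyclization (I2, DMSO) would give the 5,7-dihydroxyflavone A8, selective 7-O-methylation would give 17 of the chosen route, and hydrogenolysis would finish.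
- In favour: the closure is biomimetic and mild, the ring formed is symmetrical, and the chalcone-to-flavone step is thoroughly established. It meets the chosen route at 17, so the last step is equal.
- Against: ring A is the trivial part of the target and is available as 7 with the 5-OH/7-OMe pattern in place. A7 is a labile polycarbonyl compound that can also close by aldol reaction of C2 onto C7, lactonize to a pyrone, or suffer Michael addition at its enone. An extra selective methylation is needed, and ring B must still be prefabricated.
- Comparison: the chosen plan puts its key step where the structural difficulty lies, whereas this alternative puts it where there is none. Step economy is expected to be clearly worse.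

Key step: step 7

Remark on the chemistry: the mapping of furan C2–C5 onto C2'–C5' and of the alkyne carbons onto C1'/C6' was checked and needs no correction. Aldehyde 11 is taken from ethyl diethoxyacetate and not from an oxalate ester, which removes a reduction–oxidation pair, and the 5-OH is carried unprotected throughout.

## Route

Step 1
Reactants: 1 benzyloxyacetyl chloride; 2 methyl glycolate
Product: 3 methyl 2-{[2-(benzyloxy)acetyl]oxy}acetate
Conditions: pyridine, DMAP (cat.), CH2Cl2, 0 °C to rt
Reagents that add atoms: none
Why: Esterification of a primary alcohol by an acid chloride under nucleophilic catalysis; neither partner has a competing functional group.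

Step 2
Reactants: 3 methyl 2-{[2-(benzyloxy)acetyl]oxy}acetate
Product: 4 3-(benzyloxy)-4-hydroxyfuran-2(5H)-one
Conditions: LiN(SiMe3)2 (2.2 equiv), THF, −78 °C to 0 °C; then 1 M HCl
Reagents that add atoms: none
Why: Dieckmann (intramolecular Claisen) condensation: the enolate of the benzyloxyacetyl carbon attacks the methyl ester to close the five-membered ring, and formation of the stabilized tetronate anion drives the reaction. This is the standard entry to 3-alkoxytetronic acids from O-acyl glycolates.

Step 3
Reactants: 4 3-(benzyloxy)-4-hydroxyfuran-2(5H)-one
Product: 5 3-(benzyloxy)-4-methoxyfuran-2(5H)-one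
Conditions: Me2SO4 (1.2 equiv), K2CO3, acetone, reflux
Reagents that add atoms: dimethyl sulfate, COS(=O)(=O)OC
Why: O-Alkylation of a vinylogous acid with a hard methylating agent gives the 4-methoxybutenolide (a methyl tetronate). C3 is fully substituted and the vinylogous ester is the more stable O-alkyl isomer.

Step 4
Reactants: 5 3-(benzyloxy)-4-methoxyfuran-2(5H)-one
Product: 6 tert-butyl{[3-(benzyloxy)-4-methoxyfuran-2-yl]oxy}dimethylsilane
Conditions: TBSOTf (1.2 equiv), Et3N, CH2Cl2, 0 °C; filtration under argon, used directly
Reagents that add atoms: tert-butyldimethylsilyl triflate, CC(C)(C)[Si](C)(C)OS(=O)(=O)C(F)(F)F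
Why: Soft enolization: the silyl triflate activates the lactone carbonyl and the amine removes a C5 proton, giving the aromatic 2-silyloxyfuran. This is the usual preparation of silyloxyfurans from butenolides and tetronates.

Step 5
Reactants: 7 2',6'-dihydroxy-4'-methoxyacetophenone; 8 ethyl diethoxyacetate
Product: 11 5-hydroxy-7-methoxy-4-oxo-4H-chromene-2-carbaldehyde, via diketone acetal 9 (not isolated), via chromone acetal 10 (not isolated)
Conditions: LiN(SiMe3)2 (4.2 equiv), THF, −78 °C to rt; aq. HCl work-up; then conc. HCl, AcOH, 80 °C
Reagents that add atoms: water, O
Why: Claisen condensation of the acetophenone polyanion with the activated α,α-dialkoxy ester gives the 1,3-diketone 9. Acid then closes the pyrone by cyclodehydration (the classical chromone synthesis from an o-hydroxyaryl 1,3-diketone) and hydrolyzes the acetal of 10 to the aldehyde. The second phenol remains as the chelated 5-OH.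

Step 6
Reactants: 11 5-hydroxy-7-methoxy-4-oxo-4H-chromene-2-carbaldehyde
Product: 13 2-ethynyl-5-hydroxy-7-methoxy-4H-chromen-4-one, via diazoalkene 12 (not isolated)
Conditions: dimethyl (1-diazo-2-oxopropyl)phosphonate (1.3 equiv), K2CO3 (3 equiv), MeOH, 0 °C to rt; acidify to pH 5
Reagents that add atoms: dimethyl (1-diazo-2-oxopropyl)phosphonate, CC(=O)C(=[N+]=[N-])P(=O)(OC)OC
Why: Seyferth–Gilbert homologation with the Ohira–Bestmann reagent: methanolysis liberates the diazomethylphosphonate anion, Horner–Wadsworth–Emmons-type olefination gives diazoalkene 12, and loss of N2 with a 1,2-hydrogen shift gives the terminal alkyne. Under the carbonate base the 5-OH is present as its phenoxide, which lowers the electrophilicity of the pyrone towards methoxide.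

Step 7
Reactants: 6 tert-butyl{[3-(benzyloxy)-4-methoxyfuran-2-yl]oxy}dimethylsilane; 13 2-ethynyl-5-hydroxy-7-methoxy-4H-chromen-4-one
Product: 16 3'-(benzyloxy)-5,2',5'-trihydroxy-7,4'-dimethoxyflavone, via oxanorbornadiene cycloadduct 14 (not isolated), via 2'-O-silyl hydroquinone 15 (not isolated)
Conditions: 6 (1.5 equiv), toluene, 80 °C, argon; then Bu4NF, AcOH, THF, 0 °C
Reagents that add atoms: none
Why: Proposed new method: the trioxygenated 2-silyloxyfuran 6 is a very electron-rich diene and the alkyne of 13 is a vinylogous ynone, activated through C2=C3–C4=O and further by the internal 5-OH to C4=O hydrogen bond, so a normal-demand [4+2] cycloaddition (concerted and asynchronous, or stepwise by vinylogous Mukaiyama–Michael addition and closure onto the silyloxycarbenium ion) should give oxanorbornadiene 14; the closest known reaction type is the Diels–Alder reaction of 2-silyloxyfurans with acetylenic esters and ketones, with opening of the adduct to a hydroquinone monosilyl ether. Ring B is closed by an intermolecular [4+2] annulation that forms C1'–C2' and C5'–C6', four ring atoms coming from the furan carbons and two from the alkyne. In 14 the bridgehead ketal C2'–O bond ionizes with help from the silyloxy oxygen and the C4' methoxy group, the C5' proton is lost and arene 15 results; buffered fluoride then removes the silyl group to give 16. No stereocenter remains, because the two bridgehead centers of 14 are destroyed on aromatization. The step needs regioselectivity and chemoselectivity. Furan C5, the nucleophilic terminus of the silyl dienolate and further activated by the adjacent methoxy group, should bond to the terminal alkyne carbon, which is the unhindered δ-position of the acceptor; this polarity match places the benzyloxy carbon at C3'. The alkyne should react in preference to the chromone C2=C3 bond because that bond is a trisubstituted, donor-substituted vinylogous ester and a poor dienophile. The excess of 6 covers loss by protonation from the chelated 5-OH, and the fluoride work-up also removes any silyl group transferred to that oxygen.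

Step 8
Reactants: 16 3'-(benzyloxy)-5,2',5'-trihydroxy-7,4'-dimethoxyflavone
Product: 17 3'-(benzyloxy)-5-hydroxy-7,2',4',5'-tetramethoxyflavone
Conditions: MeI (2.3 equiv), K2CO3 (2.5 equiv), degassed acetone, 40 °C, argon
Reagents that add atoms: iodomethane, CI
Why: Williamson etherification: the two ring B phenoxides form and alkylate readily, whereas the 5-OH is held in a strong hydrogen bond to the C4 carbonyl and should react far more slowly with a limited amount of methyl iodide. Exclusion of air protects the hydroquinone from oxidation to the quinone.

Step 9
Reactants: 17 3'-(benzyloxy)-5-hydroxy-7,2',4',5'-tetramethoxyflavone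
Product: 18 5,3'-dihydroxy-7,2',4',5'-tetramethoxyflavone
Conditions: H2 (1 atm), Pd/C, EtOAc–MeOH, rt
Reagents that add atoms: none
Why: Catalytic hydrogenolysis of the benzyl aryl ether over Pd/C at atmospheric pressure. The flavone C2=C3 bond, part of a vinylogous ester, and the aryl methyl ethers should not be reduced under these conditions.

## Compound list

1 | benzyloxyacetyl chloride | O=C(Cl)COCc1ccccc1 | starting material
2 | methyl glycolate | COC(=O)CO | starting material
3 | methyl 2-{[2-(benzyloxy)acetyl]oxy}acetate | COC(=O)COC(=O)COCc1ccccc1 | intermediate
4 | 3-(benzyloxy)-4-hydroxyfuran-2(5H)-one | O=C1OCC(O)=C1OCc1ccccc1 | intermediate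
5 | 3-(benzyloxy)-4-methoxyfuran-2(5H)-one | COC1=C(OCc2ccccc2)C(=O)OC1 | intermediate
6 | tert-butyl{[3-(benzyloxy)-4-methoxyfuran-2-yl]oxy}dimethylsilane | COc1coc(O[Si](C)(C)C(C)(C)C)c1OCc1ccccc1 | intermediate
7 | 2',6'-dihydroxy-4'-methoxyacetophenone | CC(=O)c1c(O)cc(OC)cc1O | starting material
8 | ethyl diethoxyacetate | CCOC(OCC)C(=O)OCC | starting material
9 | 4,4-diethoxy-1-(2,6-dihydroxy-4-methoxyphenyl)butane-1,3-dione | CCOC(OCC)C(=O)CC(=O)c1c(O)cc(OC)cc1O | intermediate (not isolated)
10 | 2-(diethoxymethyl)-5-hydroxy-7-methoxy-4H-chromen-4-one | CCOC(OCC)c1cc(=O)c2c(O)cc(OC)cc2o1 | intermediate (not isolated)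
11 | 5-hydroxy-7-methoxy-4-oxo-4H-chromene-2-carbaldehyde | O=Cc1cc(=O)c2c(O)cc(OC)cc2o1 | intermediate
12 | 2-(2-diazoethenyl)-5-hydroxy-7-methoxy-4H-chromen-4-one | [N-]=[N+]=C=Cc1cc(=O)c2c(O)cc(OC)cc2o1 | intermediate (not isolated)
13 | 2-ethynyl-5-hydroxy-7-methoxy-4H-chromen-4-one | C#Cc1cc(=O)c2c(O)cc(OC)cc2o1 | intermediate
14 | 2-{6-(benzyloxy)-1-[(tert-butyldimethylsilyl)oxy]-5-methoxy-7-oxabicyclo[2.2.1]hepta-2,5-dien-2-yl}-5-hydroxy-7-methoxy-4H-chromen-4-one (racemic; one enantiomer drawn, bridgeheads necessarily cis) | COC1=C(OCc2ccccc2)[C@@]3(O[Si](C)(C)C(C)(C)C)O[C@@H]1C=C3c1cc(=O)c2c(O)cc(OC)cc2o1 | intermediate (not isolated)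
15 | 3'-(benzyloxy)-2'-[(tert-butyldimethylsilyl)oxy]-5,5'-dihydroxy-7,4'-dimethoxyflavone | COc1cc(O)c2c(=O)cc(-c3cc(O)c(OC)c(OCc4ccccc4)c3O[Si](C)(C)C(C)(C)C)oc2c1 | intermediate (not isolated)
16 | 3'-(benzyloxy)-5,2',5'-trihydroxy-7,4'-dimethoxyflavone | COc1cc(O)c2c(=O)cc(-c3cc(O)c(OC)c(OCc4ccccc4)c3O)oc2c1 | intermediate
17 | 3'-(benzyloxy)-5-hydroxy-7,2',4',5'-tetramethoxyflavone | COc1cc(O)c2c(=O)cc(-c3cc(OC)c(OC)c(OCc4ccccc4)c3OC)oc2c1 | intermediate
18 | 5,3'-dihydroxy-7,2',4',5'-tetramethoxyflavone | COc1cc(O)c2c(=O)cc(-c3cc(OC)c(OC)c(O)c3OC)oc2c1 | target

## Step count and least certain steps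

Total step count: 9. Longest linear sequence: 7 steps (steps 1 to 4, then 7 to 9); the chromone branch (steps 5 and 6) joins at step 7.

**Step 7 (key step, proposed new method).**
- What may go wrong: protodesilylation of the furan by the phenol or by traces of acid before it can react; too low a dienophilicity of the alkyne, so that the furan decomposes first; interruption after the first C–C bond (Michael addition without ring closure); or addition at chromone C2 in place of the alkyne terminus.
- Fallback (known chemistry): furan 6 is combined with methyl propiolate in toluene at 60–80 °C, the acetylenic-ester class for which silyloxyfuran cycloaddition with ring opening is established. Buffered fluoride then gives methyl 3-(benzyloxy)-2,5-dihydroxy-4-methoxybenzoate F1. Both phenols are methylated (MeI, K2CO3, DMF) to methyl 3-(benzyloxy)-2,4,5-trimethoxybenzoate F2. The lithium polyanion of acetophenone 7 (LiN(SiMe3)2, THF, −78 °C to rt) is acylated by F2 to 1-[3-(benzyloxy)-2,4,5-trimethoxyphenyl]-3-(2,6-dihydroxy-4-methoxyphenyl)propane-1,3-dione F3. Acid-catalysed cyclodehydration (p-TsOH, toluene, 80 °C) closes ring C. The fallback sets out from 6, with 7 as partner, and returns to the route at 17, so step 9 completes the synthesis.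

**Step 6.**
- What may go wrong: conjugate addition of methoxide to the newly formed enynone-type alkyne, or opening of the pyrone by attack at C2, because the homologation runs in basic methanol.
- Fallback: homologation of 11 in an aprotic medium with lithiated trimethylsilyldiazomethane (Me3SiCHN2, LiN(iPr)2, THF, −78 °C to rt; Colvin rearrangement, one extra equivalent of base for the phenol). It reaches the same diazoalkene 12 by Peterson elimination and never exposes aldehyde or alkyne to an alkoxide. It sets out from 11 and returns at 13, with no new isolable compound.

**Step 2.**
- What may go wrong: deprotonation at the glycolate carbon followed by 1,2-acyl migration (Chan rearrangement) in competition with the Dieckmann closure.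
- Fallback: the ring is assembled by a crossed Claisen condensation followed by lactonization, so that no O-acyl glycolate is ever exposed to base. Acid chloride 1 is converted with methanol and pyridine into methyl 2-(benzyloxy)acetate F4. Its lithium enolate (LiN(iPr)2, 2 equiv, THF, −78 °C) is acylated with acetoxyacetyl chloride to racemic methyl 4-(acetyloxy)-2-(benzyloxy)-3-oxobutanoate F5. HCl in methanol removes the acetate, and the freed hydroxy keto ester lactonizes. The fallback sets out from 1 and returns at 4.

**Step 8.**
- What may go wrong: aerial oxidation of the hydroquinone dianion to the quinone, or partial methylation of the 5-OH.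
- Fallback: the free hydroquinone is never exposed to base. Silyl ether 15 is isolated by omitting the fluoride treatment of step 7. Its single unchelated phenol is methylated (MeI, K2CO3, acetone) to 3'-(benzyloxy)-2'-[(tert-butyldimethylsilyl)oxy]-5-hydroxy-7,4',5'-trimethoxyflavone F6. CsF and MeI in DMF then effect desilylation with immediate methylation of the C2' oxygen. The fallback sets out from 15 and returns at 17.

## Further compounds

F1 | step 7 | methyl 3-(benzyloxy)-2,5-dihydroxy-4-methoxybenzoate | COC(=O)c1cc(O)c(OC)c(OCc2ccccc2)c1O
F2 | step 7 | methyl 3-(benzyloxy)-2,4,5-trimethoxybenzoate | COC(=O)c1cc(OC)c(OC)c(OCc2ccccc2)c1OC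
F3 | step 7 | 1-[3-(benzyloxy)-2,4,5-trimethoxyphenyl]-3-(2,6-dihydroxy-4-methoxyphenyl)propane-1,3-dione | COc1cc(O)c(C(=O)CC(=O)c2cc(OC)c(OC)c(OCc3ccccc3)c2OC)c(O)c1
F0 | step 6 | none | none
F4 | step 2 | methyl 2-(benzyloxy)acetate | COC(=O)COCc1ccccc1
F5 | step 2 | methyl 4-(acetyloxy)-2-(benzyloxy)-3-oxobutanoate (racemic) | COC(=O)C(OCc1ccccc1)C(=O)COC(C)=O
F6 | step 8 | 3'-(benzyloxy)-2'-[(tert-butyldimethylsilyl)oxy]-5-hydroxy-7,4',5'-trimethoxyflavone | COc1cc(O)c2c(=O)cc(-c3cc(OC)c(OC)c(OCc4ccccc4)c3O[Si](C)(C)C(C)(C)C)oc2c1
A1 | alternative 1 | 5,3'-bis(benzyloxy)-7,2',4',5'-tetramethoxyflavone | COc1cc(OCc2ccccc2)c2c(=O)cc(-c3cc(OC)c(OC)c(OCc4ccccc4)c3OC)oc2c1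
A2 | alternative 1 | 3-(benzyloxy)-5-methoxy-2-[2-(triphenylphosphoranylidene)acetyl]phenyl 3-(benzyloxy)-2,4,5-trimethoxybenzoate | COc1cc(OCc2ccccc2)c(C(=O)C=P(c2ccccc2)(c2ccccc2)c2ccccc2)c(OC(=O)c2cc(OC)c(OC)c(OCc3ccccc3)c2OC)c1
A3 | alternative 1 | 3-(benzyloxy)-2,4,5-trimethoxybenzoic acid | O=C(O)c1cc(OC)c(OC)c(OCc2ccccc2)c1OC
A4 | alternative 2 | 3'-isopropoxy-5,7,2',4',5'-pentamethoxyflavone | COc1cc(OC)c2c(=O)cc(-c3cc(OC)c(OC)c(OC(C)C)c3OC)oc2c1
A5 | alternative 2 | (Z)-3-(3,5-dimethoxyphenoxy)-3-(3-isopropoxy-2,4,5-trimethoxyphenyl)prop-2-enoic acid | O=C(O)/C=C(\Oc1cc(OC)cc(OC)c1)c1cc(OC)c(OC)c(OC(C)C)c1OC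
A6 | alternative 3 | (E)-3-[3-(benzyloxy)-2,4,5-trimethoxyphenyl]-1-(2,4,6-trihydroxyphenyl)prop-2-en-1-one | O=C(/C=C/c1cc(OC)c(OC)c(OCc2ccccc2)c1OC)c1c(O)cc(O)cc1O
A7 | alternative 3 | methyl (E)-9-[3-(benzyloxy)-2,4,5-trimethoxyphenyl]-3,5,7-trioxonon-8-enoate | COC(=O)CC(=O)CC(=O)CC(=O)/C=C/c1cc(OC)c(OC)c(OCc2ccccc2)c1OC
A8 | alternative 3 | 3'-(benzyloxy)-5,7-dihydroxy-2',4',5'-trimethoxyflavone | Oc1cc(O)c2c(=O)cc(-c3cc(OC)c(OC)c(OCc4ccccc4)c3OC)oc2c1
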